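**Plan**
- Retrosynthesis: the six phenols are traced to methyl ethers, the stilbene C=C is cut (phosphonate olefination of a C5 aldehyde), C2–H is traced to C2–B, and then the C3–aryl and C2–aryl bonds are cut together.
- Enabling feature: ring O1–C2–C3–C3a–C7a is the furan ring of a benzofuran whose C2=C3 bond has taken up one aryl group per carbon from opposite faces (catechol ring at C2, resorcinol ring at C3) and nothing else.
- Forward: no ring is made. A bought benzofuran (formyl masked as dioxolane) is lithiated at C2, bound to the catechol-type arylboronate and arylated at C3 by the resorcinol-type triflate in one pot. Boron is then exchanged for hydrogen, the aldehyde freed, the styryl arm attached and the ethers cleaved.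
- Stereochemistry: C3 (S) comes from the chiral ferrocenyl bisphosphine on palladium choosing the benzofuran face. C2 (S) follows from the anti 1,2-shift (aryl trans to aryl) and a retentive C–B to C–H exchange. The E-alkene comes from the phosphonate olefination.

Key step: step 3

Assumption: the sense of induction of the ferrocenyl ligand on this new substrate class cannot be predicted reliably; the (S,S)-(R,R) antipode is written, and its mirror image, equally available, would be used should the first run deliver the (2R,3R) series.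

**Route**

Step 1
Reactants: 1 1-benzofuran-5-carbaldehyde
Product: 2 5-(1,3-dioxolan-2-yl)-1-benzofuran
Conditions: HOCH2CH2OH, pyridinium p-toluenesulfonate (cat.), PhMe, reflux, azeotropic removal of water
Reagents that add atoms: ethylene glycol, OCCO
Why: Acid-catalysed acetalisation of a non-enolisable aryl aldehyde, driven by removal of water, masks the formyl group against n-BuLi and the borate of step 3, and the weak acid leaves the benzofuran untouched.

Step 2
Reactants: 3 3,5-dimethoxyphenol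
Product: 4 3,5-dimethoxyphenyl trifluoromethanesulfonate
Conditions: Tf2O, pyridine, CH2Cl2, 0 °C
Reagents that add atoms: trifluoromethanesulfonic anhydride, O=S(=O)(OS(=O)(=O)C(F)(F)F)C(F)(F)F
Why: O-Sulfonylation of a phenol with triflic anhydride and an amine base is routine and gives a halide-free electrophile for oxidative addition.

Step 3
Reactants: 2 5-(1,3-dioxolan-2-yl)-1-benzofuran; 5 2-(3,4-dimethoxyphenyl)-4,4,5,5-tetramethyl-1,3,2-dioxaborolane; 4 3,5-dimethoxyphenyl trifluoromethanesulfonate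
Product: 8 2-[(2S,3S)-3-(3,5-dimethoxyphenyl)-2-(3,4-dimethoxyphenyl)-5-(1,3-dioxolan-2-yl)-2,3-dihydro-1-benzofuran-2-yl]-4,4,5,5-tetramethyl-1,3,2-dioxaborolane (aryl groups trans; boron cis to the C3 aryl), via 2-lithio-5-(1,3-dioxolan-2-yl)-1-benzofuran 6 (not isolated), via lithium aryl(benzofuran-2-yl)pinacolatoborate 7 (not isolated)
Conditions: n-BuLi, THF, −78 °C; then 5, −78 °C → rt; then 4, Pd(OAc)2 (3 mol%), (S,S)-1,1′-bis(diphenylphosphino)-2,2′-bis[(R)-α-(dimethylamino)benzyl]ferrocene (C52H50FeN2P2, 3.6 mol%), THF, 60 °C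
Reagents that add atoms: none
Why: Proposed new method: deprotonation of 2 at C2 and addition to boronic ester 5 give borate 7, whose C2=C3 bond is bound at C3 by the cationic aryl–palladium triflate that arises from oxidative addition of 4 to ligated zerovalent palladium; this binding triggers a 1,2-shift of the dimethoxyphenyl group from boron to C2 on the face opposite to the metal, and the C3–palladium alkyl so formed, which has no β-hydrogen because C2 is fully substituted, reductively eliminates with retention to make the C3–aryl bond. The closest known reaction types are the enantioselective palladium-catalysed conjunctive cross-coupling of alkenylboron ate complexes with aryl triflates and the dearomative three-component couplings of indol-2-yl and furan-2-yl borates with carbon electrophiles; a benzofuran-2-yl borate intercepted by an aryl–palladium species has not been described. No ring is closed: the furan ring is only dearomatised while the C3–aryl and C2–aryl bonds form. Both stereocentres arise in the same anti carbometallation: the bisphosphine decides which face of the benzofuran the metal occupies (absolute configuration at C3), and the anti shift forces the migrating aryl trans to the incoming one with boron cis to it (relative configuration at C2). The step needs the metallate shift to outrun boron-to-palladium transmetallation (plain Suzuki–Miyaura biaryl formation); the halide-free system (triflate electrophile, borate made with n-BuLi) keeps palladium cationic and olefin-bound and the wide bite angle of the ferrocenyl ligand slows transmetallation, while attack at C3 and not C2 follows from the enol-ether polarisation of the 2-borylated furan ring.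

Step 4
Reactants: 8 2-[(2S,3S)-3-(3,5-dimethoxyphenyl)-2-(3,4-dimethoxyphenyl)-5-(1,3-dioxolan-2-yl)-2,3-dihydro-1-benzofuran-2-yl]-4,4,5,5-tetramethyl-1,3,2-dioxaborolane
Product: 9 2-[(2S,3S)-2-(3,4-dimethoxyphenyl)-3-(3,5-dimethoxyphenyl)-2,3-dihydro-1-benzofuran-5-yl]-1,3-dioxolane (trans)
Conditions: Bu4NF·3H2O, PhMe, 45 °C
Reagents that add atoms: none
Why: Fluoride-promoted protodeboronation of a tertiary benzylic pinacol boronate should proceed with retention (water protonates C2 of the fluoroborate on the face boron leaves), so hydrogen ends cis to the C3 aryl group, the two aryl groups stay trans, and C3 is not touched.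

Step 5
Reactants: 9 2-[(2S,3S)-2-(3,4-dimethoxyphenyl)-3-(3,5-dimethoxyphenyl)-2,3-dihydro-1-benzofuran-5-yl]-1,3-dioxolane
Product: 10 (2S,3S)-2-(3,4-dimethoxyphenyl)-3-(3,5-dimethoxyphenyl)-2,3-dihydro-1-benzofuran-5-carbaldehyde
Conditions: pyridinium p-toluenesulfonate (cat.), acetone/H2O, 50 °C
Reagents that add atoms: water, O
Why: Acid-catalysed hydrolysis of an aryl dioxolane is far faster than any reaction of the aryl methyl ethers or the cyclic benzylic ether under weak acid, and no stereocentre takes part.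

Step 6
Reactants: 10 (2S,3S)-2-(3,4-dimethoxyphenyl)-3-(3,5-dimethoxyphenyl)-2,3-dihydro-1-benzofuran-5-carbaldehyde; 11 diethyl (3,5-dimethoxybenzyl)phosphonate
Product: 12 (2S,3S)-2-(3,4-dimethoxyphenyl)-3-(3,5-dimethoxyphenyl)-5-[(E)-2-(3,5-dimethoxyphenyl)ethenyl]-2,3-dihydro-1-benzofuran
Conditions: 11, KOtBu, THF, 0 °C; then 10, 0 °C → rt
Reagents that add atoms: none
Why: Horner–Wadsworth–Emmons olefination of a non-enolisable aryl aldehyde with a benzylic phosphonate anion should give the E-stilbene, and the benzylic C2–H and C3–H are not acidic enough to be touched by the alkoxide.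

Step 7
Reactants: 12 (2S,3S)-2-(3,4-dimethoxyphenyl)-3-(3,5-dimethoxyphenyl)-5-[(E)-2-(3,5-dimethoxyphenyl)ethenyl]-2,3-dihydro-1-benzofuran
Product: 13 4-[(2S,3S)-3-(3,5-dihydroxyphenyl)-5-[(E)-2-(3,5-dihydroxyphenyl)ethenyl]-2,3-dihydro-1-benzofuran-2-yl]benzene-1,2-diol (CNP0207985.1)
Conditions: BBr3 (excess), CH2Cl2, −78 → 0 °C; then H2O
Reagents that add atoms: none
Why: Boron tribromide cleavage of aryl methyl ethers (bromide attack on the methyl group of each O–B adduct) should free all six phenols; a reversible ionisation of the benzylic C2–O bond would reclose to the favoured trans ring and C3 is never involved, so the (2S,3S) configuration should be kept.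

**Compound list**

1 | 1-benzofuran-5-carbaldehyde | O=Cc1ccc2occc2c1 | starting material
2 | 5-(1,3-dioxolan-2-yl)-1-benzofuran | c1cc2cc(C3OCCO3)ccc2o1 | intermediate
3 | 3,5-dimethoxyphenol | COc1cc(O)cc(OC)c1 | starting material
4 | 3,5-dimethoxyphenyl trifluoromethanesulfonate | COc1cc(OC)cc(OS(=O)(=O)C(F)(F)F)c1 | intermediate
5 | 2-(3,4-dimethoxyphenyl)-4,4,5,5-tetramethyl-1,3,2-dioxaborolane | COc1ccc(B2OC(C)(C)C(C)(C)O2)cc1OC | starting material
6 | 2-lithio-5-(1,3-dioxolan-2-yl)-1-benzofuran | [Li]c1cc2cc(C3OCCO3)ccc2o1 | intermediate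
7 | lithium (3,4-dimethoxyphenyl)[5-(1,3-dioxolan-2-yl)-1-benzofuran-2-yl](pinacolato)borate | [Li+].COc1ccc([B-]2(c3cc4cc(C5OCCO5)ccc4o3)OC(C)(C)C(C)(C)O2)cc1OC | intermediate
8 | 2-[(2S,3S)-3-(3,5-dimethoxyphenyl)-2-(3,4-dimethoxyphenyl)-5-(1,3-dioxolan-2-yl)-2,3-dihydro-1-benzofuran-2-yl]-4,4,5,5-tetramethyl-1,3,2-dioxaborolane | O1CCOC1c1ccc2c(c1)[C@H](c1cc(OC)cc(OC)c1)[C@@](B1OC(C)(C)C(C)(C)O1)(c1ccc(OC)c(OC)c1)O2 | intermediate
9 | 2-[(2S,3S)-2-(3,4-dimethoxyphenyl)-3-(3,5-dimethoxyphenyl)-2,3-dihydro-1-benzofuran-5-yl]-1,3-dioxolane | O1CCOC1c1ccc2c(c1)[C@H](c1cc(OC)cc(OC)c1)[C@@H](c1ccc(OC)c(OC)c1)O2 | intermediate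
10 | (2S,3S)-2-(3,4-dimethoxyphenyl)-3-(3,5-dimethoxyphenyl)-2,3-dihydro-1-benzofuran-5-carbaldehyde | O=Cc1ccc2c(c1)[C@H](c1cc(OC)cc(OC)c1)[C@@H](c1ccc(OC)c(OC)c1)O2 | intermediate
11 | diethyl (3,5-dimethoxybenzyl)phosphonate | CCOP(=O)(Cc1cc(OC)cc(OC)c1)OCC | starting material
12 | (2S,3S)-2-(3,4-dimethoxyphenyl)-3-(3,5-dimethoxyphenyl)-5-[(E)-2-(3,5-dimethoxyphenyl)ethenyl]-2,3-dihydro-1-benzofuran | COc1cc(OC)cc(/C=C/c2ccc3c(c2)[C@H](c2cc(OC)cc(OC)c2)[C@@H](c2ccc(OC)c(OC)c2)O3)c1 | intermediate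
13 | 4-[(2S,3S)-3-(3,5-dihydroxyphenyl)-5-[(E)-2-(3,5-dihydroxyphenyl)ethenyl]-2,3-dihydro-1-benzofuran-2-yl]benzene-1,2-diol | Oc1cc(O)cc(/C=C/c2ccc3c(c2)[C@H](c2cc(O)cc(O)c2)[C@@H](c2ccc(O)c(O)c2)O3)c1 | target

**Count and risks**

Total step count: 7. Longest linear sequence: 6 steps (1 → 2 → 8 → 9 → 10 → 12 → 13; steps 1, 3, 4, 5, 6, 7).

Steps most likely to fail:

1. Step 3 (Proposed new method). What may go wrong: boron-to-palladium transmetallation overtakes the metallate shift so that simple biaryls form, or the ligand discriminates the two benzofuran faces poorly. The fallback uses known chemistry only, sets out from compound 2 and comes back at compound 10.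
   - Lithio compound 6, made from 2 as before, would be transmetallated with ZnCl2 to [5-(1,3-dioxolan-2-yl)-1-benzofuran-2-yl]zinc chloride F1.
   - Negishi coupling of F1 with 4-bromo-1,2-dimethoxybenzene (Pd(PPh3)4, THF, 60 °C) would give 2-(3,4-dimethoxyphenyl)-5-(1,3-dioxolan-2-yl)-1-benzofuran F2.
   - Electrophilic bromination at C3 with N-bromosuccinimide (MeCN, 0 °C) would give 3-bromo-2-(3,4-dimethoxyphenyl)-5-(1,3-dioxolan-2-yl)-1-benzofuran F3.
   - Suzuki–Miyaura coupling with 3,5-dimethoxyphenylboronic acid (Pd(PPh3)4, K2CO3, dioxane/H2O, 90 °C) would give 3-(3,5-dimethoxyphenyl)-2-(3,4-dimethoxyphenyl)-5-(1,3-dioxolan-2-yl)-1-benzofuran F4.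
   - Hydrogenation over palladium on carbon under hydrogen pressure adds both hydrogens to one face and should give the racemic cis-2,3-diaryl-2,3-dihydrobenzofuran acetal F5.
   - CF3CO2H in wet CH2Cl2 should equilibrate C2 through the ring-opened benzylic cation to the trans isomer and hydrolyse the acetal, giving the racemic trans aldehyde F6.
   - Preparative chromatography of F6 on a chiral stationary phase would return the (2S,3S) aldehyde 10.

2. Step 4. What may go wrong: protonation runs through a free, planar benzylic carbanion instead of front-side delivery, so that configuration at C2 is lost and the cis epimer forms. The fallback trades kinetic retention for thermodynamic control; it sets out from compound 8 and comes back at compound 10. The crude protodeboronation product, containing 2-[(2R,3S)-2-(3,4-dimethoxyphenyl)-3-(3,5-dimethoxyphenyl)-2,3-dihydro-1-benzofuran-5-yl]-1,3-dioxolane F7 (the cis epimer of 9), would be treated with CF3CO2H in wet CH2Cl2. Reversible ionisation of the C2–O bond (cation stabilised by the para-methoxy group of the C2 aryl) and reclosure should move C2 to the more stable trans arrangement. C3, the centre fixed by the catalyst, is untouched, and the acetal is hydrolysed in the same operation to give 10.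

3. Step 7. What may go wrong: the Lewis acid ionises the benzylic C2–O bond irreversibly (loss of the C3 proton to a ring-opened triarylethene), or the electron-rich stilbene oligomerises during ether cleavage. The fallback carries the six phenols as benzyl ethers from the outset and frees them at −78 °C; it sets out from compound 2 and comes back at compound 13.
   - Commercial 3,5-bis(benzyloxy)phenol would be triflated (Tf2O, pyridine, CH2Cl2, 0 °C) to 3,5-bis(benzyloxy)phenyl trifluoromethanesulfonate F8.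
   - Commercial 4-bromo-1,2-bis(benzyloxy)benzene would undergo Miyaura borylation (bis(pinacolato)diboron, KOAc, PdCl2[1,1′-bis(diphenylphosphino)ferrocene], dioxane, 90 °C) to 2-[3,4-bis(benzyloxy)phenyl]-4,4,5,5-tetramethyl-1,3,2-dioxaborolane F9.
   - Lithio compound 6 and F9 would give lithium [3,4-bis(benzyloxy)phenyl][5-(1,3-dioxolan-2-yl)-1-benzofuran-2-yl](pinacolato)borate F10.
   - Coupling of F10 with F8 under the conditions of step 3 should give 2-[(2S,3S)-3-[3,5-bis(benzyloxy)phenyl]-2-[3,4-bis(benzyloxy)phenyl]-5-(1,3-dioxolan-2-yl)-2,3-dihydro-1-benzofuran-2-yl]-4,4,5,5-tetramethyl-1,3,2-dioxaborolane F11.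
   - Protodeboronation as in step 4 would give 2-[(2S,3S)-2-[3,4-bis(benzyloxy)phenyl]-3-[3,5-bis(benzyloxy)phenyl]-2,3-dihydro-1-benzofuran-5-yl]-1,3-dioxolane F12.
   - Hydrolysis as in step 5 would give (2S,3S)-2-[3,4-bis(benzyloxy)phenyl]-3-[3,5-bis(benzyloxy)phenyl]-2,3-dihydro-1-benzofuran-5-carbaldehyde F13.
   - Diethyl [3,5-bis(benzyloxy)benzyl]phosphonate F14 would be made from commercial 3,5-bis(benzyloxy)benzyl bromide and P(OEt)3 by Michaelis–Arbuzov reaction.
   - Olefination of F13 with F14 as in step 6 would give (2S,3S)-2-[3,4-bis(benzyloxy)phenyl]-3-[3,5-bis(benzyloxy)phenyl]-5-[(E)-2-[3,5-bis(benzyloxy)phenyl]ethenyl]-2,3-dihydro-1-benzofuran F15.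
   - BCl3 with pentamethylbenzene as benzyl-cation scavenger (CH2Cl2, −78 °C; then H2O) should remove all six benzyl groups without touching the alkene and return target 13.

Further compounds
F1 | step 3 | [5-(1,3-dioxolan-2-yl)-1-benzofuran-2-yl]zinc chloride | Cl[Zn]c1cc2cc(C3OCCO3)ccc2o1
F2 | step 3 | 2-(3,4-dimethoxyphenyl)-5-(1,3-dioxolan-2-yl)-1-benzofuran | COc1ccc(-c2cc3cc(C4OCCO4)ccc3o2)cc1OC
F3 | step 3 | 3-bromo-2-(3,4-dimethoxyphenyl)-5-(1,3-dioxolan-2-yl)-1-benzofuran | COc1ccc(-c2oc3ccc(C4OCCO4)cc3c2Br)cc1OC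
F4 | step 3 | 3-(3,5-dimethoxyphenyl)-2-(3,4-dimethoxyphenyl)-5-(1,3-dioxolan-2-yl)-1-benzofuran | COc1cc(OC)cc(-c2c(-c3ccc(OC)c(OC)c3)oc3ccc(C4OCCO4)cc23)c1
F5 | step 3 | racemic cis-2-[2-(3,4-dimethoxyphenyl)-3-(3,5-dimethoxyphenyl)-2,3-dihydro-1-benzofuran-5-yl]-1,3-dioxolane, (2R,3S) and (2S,3R) forms | O1CCOC1c1ccc2c(c1)[C@H](c1cc(OC)cc(OC)c1)[C@H](c1ccc(OC)c(OC)c1)O2.O1CCOC1c1ccc2c(c1)[C@@H](c1cc(OC)cc(OC)c1)[C@@H](c1ccc(OC)c(OC)c1)O2
F6 | step 3 | racemic trans-2-(3,4-dimethoxyphenyl)-3-(3,5-dimethoxyphenyl)-2,3-dihydro-1-benzofuran-5-carbaldehyde, (2S,3S) and (2R,3R) forms | O=Cc1ccc2c(c1)[C@H](c1cc(OC)cc(OC)c1)[C@@H](c1ccc(OC)c(OC)c1)O2.O=Cc1ccc2c(c1)[C@@H](c1cc(OC)cc(OC)c1)[C@H](c1ccc(OC)c(OC)c1)O2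
F7 | step 4 | 2-[(2R,3S)-2-(3,4-dimethoxyphenyl)-3-(3,5-dimethoxyphenyl)-2,3-dihydro-1-benzofuran-5-yl]-1,3-dioxolane | O1CCOC1c1ccc2c(c1)[C@H](c1cc(OC)cc(OC)c1)[C@H](c1ccc(OC)c(OC)c1)O2
F8 | step 7 | 3,5-bis(benzyloxy)phenyl trifluoromethanesulfonate | O=S(=O)(Oc1cc(OCc2ccccc2)cc(OCc2ccccc2)c1)C(F)(F)F
F9 | step 7 | 2-[3,4-bis(benzyloxy)phenyl]-4,4,5,5-tetramethyl-1,3,2-dioxaborolane | CC1(C)OB(c2ccc(OCc3ccccc3)c(OCc3ccccc3)c2)OC1(C)C
F10 | step 7 | lithium [3,4-bis(benzyloxy)phenyl][5-(1,3-dioxolan-2-yl)-1-benzofuran-2-yl](pinacolato)borate | [Li+].CC1(C)O[B-](c2cc3cc(C4OCCO4)ccc3o2)(c2ccc(OCc3ccccc3)c(OCc3ccccc3)c2)OC1(C)C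
F11 | step 7 | 2-[(2S,3S)-3-[3,5-bis(benzyloxy)phenyl]-2-[3,4-bis(benzyloxy)phenyl]-5-(1,3-dioxolan-2-yl)-2,3-dihydro-1-benzofuran-2-yl]-4,4,5,5-tetramethyl-1,3,2-dioxaborolane | O1CCOC1c1ccc2c(c1)[C@H](c1cc(OCc3ccccc3)cc(OCc3ccccc3)c1)[C@@](B1OC(C)(C)C(C)(C)O1)(c1ccc(OCc3ccccc3)c(OCc3ccccc3)c1)O2
F12 | step 7 | 2-[(2S,3S)-2-[3,4-bis(benzyloxy)phenyl]-3-[3,5-bis(benzyloxy)phenyl]-2,3-dihydro-1-benzofuran-5-yl]-1,3-dioxolane | O1CCOC1c1ccc2c(c1)[C@H](c1cc(OCc3ccccc3)cc(OCc3ccccc3)c1)[C@@H](c1ccc(OCc3ccccc3)c(OCc3ccccc3)c1)O2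
F13 | step 7 | (2S,3S)-2-[3,4-bis(benzyloxy)phenyl]-3-[3,5-bis(benzyloxy)phenyl]-2,3-dihydro-1-benzofuran-5-carbaldehyde | O=Cc1ccc2c(c1)[C@H](c1cc(OCc3ccccc3)cc(OCc3ccccc3)c1)[C@@H](c1ccc(OCc3ccccc3)c(OCc3ccccc3)c1)O2
F14 | step 7 | diethyl [3,5-bis(benzyloxy)benzyl]phosphonate | CCOP(=O)(Cc1cc(OCc2ccccc2)cc(OCc2ccccc2)c1)OCC
F15 | step 7 | (2S,3S)-2-[3,4-bis(benzyloxy)phenyl]-3-[3,5-bis(benzyloxy)phenyl]-5-[(E)-2-[3,5-bis(benzyloxy)phenyl]ethenyl]-2,3-dihydro-1-benzofuran | c1ccccc1COc1cc(OCc2ccccc2)cc(/C=C/c2ccc3c(c2)[C@H](c2cc(OCc4ccccc4)cc(OCc4ccccc4)c2)[C@@H](c2ccc(OCc4ccccc4)c(OCc4ccccc4)c2)O3)c1
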